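## Retrosynthetic overview

- Ring A is a benzene with the ring oxygen on C8a, the C4 carbon on C4a, methoxyls on C5, C6 and C7, and hydrogen on C8. That is the pattern left when a dimethoxy vinylketene (C8a, C6, C7, C8) is joined to a methoxyalkyne (C4a, C5).
- Key disconnection: C4a–C8a and C5–C6 (C8–C8a re-formed), back to 2,3-dimethoxycyclobut-2-en-1-one 4 and methoxyalkyne 20, which already carries the C4–C3–C2 chain and ring B.
- Ring C is closed afterwards by intramolecular Mitsunobu etherification O1–C2 with inversion. C4 is then oxidised to the ketone and the benzyl ethers are removed.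
- Alkyne 20 comes from aldehyde 16 and lithium methoxyacetylide. Aldehyde 16 comes from an Evans glycolate syn-aldol on aldehyde 8, which sets C3 and the pre-inversion C2.
- Cyclobutenone 4 comes from dimethyl squarate by reduction, acetylation and reductive loss of the acetoxy group. Ring order: B (bought), A (step 14), C (step 16).

Key step: step 14

Remark: flavanone numbering (O1, C2, C3, C4, C4a–C8a) is used for the chain; the carbinol carbon that becomes C4 is carried as both epimers because step 18 makes it the ketone, and the CIP descriptor of the neighbouring methoxy carbon changes with the protecting groups although its configuration does not.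

## Route

Step 1
Reactants: 1 dimethyl squarate
Product: 2 4-hydroxy-2,3-dimethoxycyclobut-2-en-1-one (racemic)
Conditions: LiAlH(OtBu)3 (1.05 equiv), THF, −78 °C; cold neutral aqueous work-up
Reagents that add atoms: none
Why: 1,2-Hydride reduction of one ketone of a squarate diester by a bulky alkoxyaluminium hydride, the remaining vinylogous ester carbonyl being too unreactive to be reduced at −78 °C; acid is avoided because it would transpose the product to the semisquarate.

Step 2
Reactants: 2 4-hydroxy-2,3-dimethoxycyclobut-2-en-1-one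
Product: 3 2,3-dimethoxy-4-oxocyclobut-2-en-1-yl acetate (racemic)
Conditions: Ac2O, pyridine, DMAP (cat.), CH2Cl2, 0 °C
Reagents that add atoms: acetic anhydride CC(=O)OC(C)=O
Why: DMAP-catalysed O-acylation of a secondary alcohol under basic conditions, which the acid-labile 4-oxycyclobutenone should tolerate.

Step 3
Reactants: 3 2,3-dimethoxy-4-oxocyclobut-2-en-1-yl acetate
Product: 4 2,3-dimethoxycyclobut-2-en-1-one
Conditions: SmI2 (2.2 equiv), THF–MeOH, −78 °C
Reagents that add atoms: none
Why: Reductive cleavage of an α-acyloxy ketone by SmI2, with protonation by methanol expected at the hydrogen-bearing ring carbon (the allylic terminus remote from the methoxy group, as for alkoxyallyl anions) so that both methoxyls stay on the conjugated double bond; the low temperature should prevent electrocyclic ring opening.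

Step 4
Reactants: 5 methyl 3,5-dihydroxy-4-methoxybenzoate
Product: 6 methyl 3,5-bis(benzyloxy)-4-methoxybenzoate
Conditions: BnBr (2.4 equiv), K2CO3, DMF, 60 °C
Reagents that add atoms: benzyl bromide BrCc1ccccc1
Why: Williamson etherification of both phenols.

Step 5
Reactants: 6 methyl 3,5-bis(benzyloxy)-4-methoxybenzoate
Product: 7 [3,5-bis(benzyloxy)-4-methoxyphenyl]methanol
Conditions: LiAlH4, THF, 0 °C
Reagents that add atoms: none
Why: Hydride reduction of an aryl ester to the benzylic alcohol.

Step 6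
Reactants: 7 [3,5-bis(benzyloxy)-4-methoxyphenyl]methanol
Product: 8 3,5-bis(benzyloxy)-4-methoxybenzaldehyde
Conditions: MnO2, CH2Cl2, rt
Reagents that add atoms: none
Why: Selective oxidation of a benzylic alcohol to the aldehyde by MnO2 without over-oxidation.

Step 7
Reactants: 9 (R)-4-benzyloxazolidin-2-one; 10 methoxyacetyl chloride
Product: 11 (R)-4-benzyl-3-(2-methoxyacetyl)oxazolidin-2-one
Conditions: n-BuLi, THF, −78 °C; then 10, −78 → 0 °C
Reagents that add atoms: none
Why: N-Acylation of the lithiated oxazolidinone by an acid chloride.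

Step 8
Reactants: 11 (R)-4-benzyl-3-(2-methoxyacetyl)oxazolidin-2-one; 8 3,5-bis(benzyloxy)-4-methoxybenzaldehyde
Product: 13 (4R)-4-benzyl-3-[(2R,3S)-3-[3,5-bis(benzyloxy)-4-methoxyphenyl]-3-hydroxy-2-methoxypropanoyl]oxazolidin-2-one, via dibutylboron Z-enolate 12 (not isolated)
Conditions: Bu2BOTf, Et3N, CH2Cl2, 0 °C; then 8, −78 → 0 °C; H2O2, pH 7 buffer, MeOH, 0 °C
Reagents that add atoms: none
Why: Evans glycolate syn-aldol, in which the Z boron enolate reacts through a closed chair transition state on the face opposite the auxiliary benzyl group, setting the methoxy carbon (future C3, R) and the carbinol carbon (future C2 before inversion, S) in a 2,3-syn relationship.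

Step 9
Reactants: 13 the syn-aldol imide
Product: 14 (2R,3S)-3-[3,5-bis(benzyloxy)-4-methoxyphenyl]-3-hydroxy-N,2-dimethoxy-N-methylpropanamide
Conditions: MeNHOMe·HCl, AlMe3, THF, −15 → 0 °C; aq potassium sodium tartrate
Reagents that add atoms: N,O-dimethylhydroxylamine hydrochloride CNOC.Cl
Why: Aluminium amide transamination of the imide to the Weinreb amide, assisted by the free β-hydroxyl, which releases the auxiliary without touching either stereocentre.

Step 10
Reactants: 14 the β-hydroxy Weinreb amide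
Product: 15 (2R,3S)-3-[3,5-bis(benzyloxy)-4-methoxyphenyl]-N,2-dimethoxy-N-methyl-3-(triethylsilyloxy)propanamide
Conditions: TESCl, imidazole, DMF, 0 °C → rt
Reagents that add atoms: chlorotriethylsilane CC[Si](Cl)(CC)CC
Why: Imidazole-mediated silylation of the secondary benzylic alcohol.

Step 11
Reactants: 15 the silylated Weinreb amide
Product: 16 (2R,3S)-3-[3,5-bis(benzyloxy)-4-methoxyphenyl]-2-methoxy-3-(triethylsilyloxy)propanal
Conditions: i-Bu2AlH, THF, −78 °C; aq potassium sodium tartrate
Reagents that add atoms: none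
Why: Weinreb amide reduction, which stops at the aldehyde oxidation level; the α-methoxy aldehyde is used at once to avoid epimerisation.

Step 12
Reactants: 16 the α-methoxy aldehyde; 17 chloroacetaldehyde dimethyl acetal
Product: 19 (4S,5S)-5-[3,5-bis(benzyloxy)-4-methoxyphenyl]-1,4-dimethoxy-5-(triethylsilyloxy)pent-1-yn-3-ol (both C3 epimers), via lithium methoxyacetylide 18 (not isolated)
Conditions: 17 (2 equiv), LiNEt2 (3 equiv per 17), THF, 0 °C; then 16, −78 °C; pH 7 buffer
Reagents that add atoms: none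
Why: Double dehydrohalogenation–elimination of the chloroacetal gives the lithium alkoxyacetylide, which adds 1,2 to the aldehyde; the facial selectivity is irrelevant because this carbinol becomes the C4 ketone.

Step 13
Reactants: 19 the propargylic alcohol
Product: 20 (4R,5S)-5-[3,5-bis(benzyloxy)-4-methoxyphenyl]-3-(tert-butyldimethylsilyloxy)-1,4-dimethoxy-5-(triethylsilyloxy)pent-1-yne (both C3 epimers)
Conditions: TBSCl, imidazole, DMAP (cat.), DMF, rt
Reagents that add atoms: tert-butyldimethylsilyl chloride CC(C)(C)[Si](C)(C)Cl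
Why: Silylation under basic conditions, chosen because the ynol ether carbinol would rearrange to an unsaturated ester under acid.

Step 14
Reactants: 20 the methoxyalkyne; 4 2,3-dimethoxycyclobut-2-en-1-one
Product: 25 2-[(2R,3S)-3-[3,5-bis(benzyloxy)-4-methoxyphenyl]-1-(tert-butyldimethylsilyloxy)-2-methoxy-3-(triethylsilyloxy)propyl]-3,4,5-trimethoxyphenol (both C1 epimers), via vinylketene 21 (not isolated), via 4-vinylcyclobutenone 22 (not isolated), via dienylketene 23 (not isolated), via cyclohexadienone 24 (not isolated)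
Conditions: 4 (1.5 equiv), toluene, sealed tube, 80 °C then 145 °C
Reagents that add atoms: none
Why: Danheiser benzannulation: four-electron electrocyclic opening of 4 gives vinylketene 21, whose ketene carbon is attacked by the nucleophilic, chain-bearing carbon of ynol ether 20 in a regiospecific [2+2] cycloaddition to 22; four-electron opening of 22 gives Z-dienylketene 23, which closes to dienone 24 and tautomerises to phenol 25. The closest known reaction type is the aromatic annulation of cyclobutenones (3-oxygenated ones included) with alkoxyalkynes, of which a 2,3-dialkoxycyclobutenone partner is an extension of scope. Ring A is closed by six-electron electrocyclisation forming C8–C8a, after the [2+2] step and the second ring opening have set C4a–C8a and C5–C6. No stereocentre is created, since the quaternary carbon of 22 is lost on ring opening and the silyl-protected chain centres are untouched by the neutral thermal conditions. The step needs regioselectivity in the [2+2] addition, secured by the polarity of the ynol ether (its methoxy carbon becomes C5 and its chain carbon C4a), and inward rotation of the vinyl group in opening 22, secured by the outward preference of the methoxy donor on the same carbon.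

Step 15
Reactants: 25 the benzannulation phenol
Product: 26 2-[(2R,3S)-3-[3,5-bis(benzyloxy)-4-methoxyphenyl]-1-(tert-butyldimethylsilyloxy)-3-hydroxy-2-methoxypropyl]-3,4,5-trimethoxyphenol (both C1 epimers)
Conditions: HF·pyridine, excess pyridine, THF, 0 °C
Reagents that add atoms: none
Why: Buffered fluoride cleaves the triethylsilyl ether much faster than the tert-butyldimethylsilyl ether, and the buffering should keep the electron-rich C4 benzylic ether from ionising.

Step 16
Reactants: 26 the phenol alcohol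
Product: 27 (2R,3R)-2-[3,5-bis(benzyloxy)-4-methoxyphenyl]-4-(tert-butyldimethylsilyloxy)-3,5,6,7-tetramethoxychromane (both C4 epimers)
Conditions: PPh3, DIAD, THF, 0 °C → rt
Reagents that add atoms: none
Why: Intramolecular Mitsunobu etherification in which the C8a phenol displaces the activated benzylic hydroxyl by six-membered SN2 closure with inversion, turning the 2S carbinol into C2 (R) and giving the 2,3-trans chromane.

Step 17
Reactants: 27 the silylated chromane
Product: 28 (2R,3S)-2-[3,5-bis(benzyloxy)-4-methoxyphenyl]-3,5,6,7-tetramethoxychroman-4-ol (both C4 epimers)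
Conditions: Bu4NF, THF, 0 °C → rt
Reagents that add atoms: none
Why: Fluoride cleavage of the silyl ether under basic conditions that cannot ionise C4.

Step 18
Reactants: 28 the chroman-4-ol
Product: 29 (2R,3R)-2-[3,5-bis(benzyloxy)-4-methoxyphenyl]-3,5,6,7-tetramethoxychroman-4-one
Conditions: Dess–Martin periodinane, NaHCO3, CH2Cl2, 0 °C → rt
Reagents that add atoms: none
Why: Buffered Dess–Martin oxidation of the benzylic alcohol converges both C4 epimers on the ketone, and any enolisation at C3 can only return the more stable 2,3-trans isomer.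

Step 19
Reactants: 29 the dibenzyl flavanone
Product: 30 (2R,3R)-2-(3,5-dihydroxy-4-methoxyphenyl)-3,5,6,7-tetramethoxychroman-4-one (CNP0075603.1)
Conditions: H2 (1 atm), Pd/C, EtOAc–MeOH, rt
Reagents that add atoms: none
Why: Neutral hydrogenolysis of the two aryl benzyl ethers, which should leave the electron-rich aryl ketone, the C2–O1 bond and both stereocentres untouched.

## Compound list

R in 22–24 is the (2R,3S)-3-[3,5-bis(benzyloxy)-4-methoxyphenyl]-1-(tert-butyldimethylsilyloxy)-2-methoxy-3-(triethylsilyloxy)propyl chain of 25.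

1 | dimethyl squarate (3,4-dimethoxycyclobut-3-ene-1,2-dione) | COC1=C(OC)C(=O)C1=O | starting material
2 | 4-hydroxy-2,3-dimethoxycyclobut-2-en-1-one (racemic) | COC1=C(OC)C(=O)C1O | intermediate
3 | 2,3-dimethoxy-4-oxocyclobut-2-en-1-yl acetate (racemic) | COC1=C(OC)C(=O)C1OC(C)=O | intermediate
4 | 2,3-dimethoxycyclobut-2-en-1-one | COC1=C(OC)C(=O)C1 | intermediate
5 | methyl 3,5-dihydroxy-4-methoxybenzoate | COC(=O)c1cc(O)c(OC)c(O)c1 | starting material
6 | methyl 3,5-bis(benzyloxy)-4-methoxybenzoate | COC(=O)c1cc(OCc2ccccc2)c(OC)c(OCc2ccccc2)c1 | intermediate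
7 | [3,5-bis(benzyloxy)-4-methoxyphenyl]methanol | OCc1cc(OCc2ccccc2)c(OC)c(OCc2ccccc2)c1 | intermediate
8 | 3,5-bis(benzyloxy)-4-methoxybenzaldehyde | O=Cc1cc(OCc2ccccc2)c(OC)c(OCc2ccccc2)c1 | intermediate
9 | (R)-4-benzyloxazolidin-2-one | O=C1N[C@H](Cc2ccccc2)CO1 | starting material
10 | methoxyacetyl chloride | COCC(Cl)=O | starting material
11 | (R)-4-benzyl-3-(2-methoxyacetyl)oxazolidin-2-one | COCC(=O)N1[C@H](Cc2ccccc2)COC1=O | intermediate
12 | dibutylboron (Z)-enolate of 11 | CO/C=C(\OB(CCCC)CCCC)N1[C@H](Cc2ccccc2)COC1=O | intermediate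
13 | (4R)-4-benzyl-3-[(2R,3S)-3-[3,5-bis(benzyloxy)-4-methoxyphenyl]-3-hydroxy-2-methoxypropanoyl]oxazolidin-2-one | O=C([C@H](OC)[C@@H](O)c1cc(OCc2ccccc2)c(OC)c(OCc2ccccc2)c1)N1[C@H](Cc2ccccc2)COC1=O | intermediate
14 | (2R,3S)-3-[3,5-bis(benzyloxy)-4-methoxyphenyl]-3-hydroxy-N,2-dimethoxy-N-methylpropanamide | CON(C)C(=O)[C@H](OC)[C@@H](O)c1cc(OCc2ccccc2)c(OC)c(OCc2ccccc2)c1 | intermediate
15 | (2R,3S)-3-[3,5-bis(benzyloxy)-4-methoxyphenyl]-N,2-dimethoxy-N-methyl-3-(triethylsilyloxy)propanamide | CON(C)C(=O)[C@H](OC)[C@@H](O[Si](CC)(CC)CC)c1cc(OCc2ccccc2)c(OC)c(OCc2ccccc2)c1 | intermediate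
16 | (2R,3S)-3-[3,5-bis(benzyloxy)-4-methoxyphenyl]-2-methoxy-3-(triethylsilyloxy)propanal | O=C[C@H](OC)[C@@H](O[Si](CC)(CC)CC)c1cc(OCc2ccccc2)c(OC)c(OCc2ccccc2)c1 | intermediate
17 | chloroacetaldehyde dimethyl acetal (2-chloro-1,1-dimethoxyethane) | COC(CCl)OC | starting material
18 | lithium methoxyacetylide | [Li]C#COC | intermediate
19 | (4S,5S)-5-[3,5-bis(benzyloxy)-4-methoxyphenyl]-1,4-dimethoxy-5-(triethylsilyloxy)pent-1-yn-3-ol, both C3 epimers | COC#CC(O)[C@H](OC)[C@@H](O[Si](CC)(CC)CC)c1cc(OCc2ccccc2)c(OC)c(OCc2ccccc2)c1 | intermediate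
20 | (4R,5S)-5-[3,5-bis(benzyloxy)-4-methoxyphenyl]-3-(tert-butyldimethylsilyloxy)-1,4-dimethoxy-5-(triethylsilyloxy)pent-1-yne, both C3 epimers | COC#CC(O[Si](C)(C)C(C)(C)C)[C@H](OC)[C@@H](O[Si](CC)(CC)CC)c1cc(OCc2ccccc2)c(OC)c(OCc2ccccc2)c1 | intermediate
21 | 2,3-dimethoxybuta-1,3-dien-1-one (vinylketene) | C=C(OC)C(OC)=C=O | intermediate
22 | 3,4-dimethoxy-4-(1-methoxyethenyl)-2-R-cyclobut-2-en-1-one, mixture at the ring quaternary carbon | C=C(OC)C1(OC)C(OC)=C(C1=O)C(O[Si](C)(C)C(C)(C)C)[C@H](OC)[C@@H](O[Si](CC)(CC)CC)c1cc(OCc2ccccc2)c(OC)c(OCc2ccccc2)c1 | intermediate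
23 | (3Z)-3,4,5-trimethoxy-2-R-hexa-1,3,5-trien-1-one (dienylketene) | C=C(OC)/C(OC)=C(/OC)C(=C=O)C(O[Si](C)(C)C(C)(C)C)[C@H](OC)[C@@H](O[Si](CC)(CC)CC)c1cc(OCc2ccccc2)c(OC)c(OCc2ccccc2)c1 | intermediate
24 | 3,4,5-trimethoxy-2-R-cyclohexa-2,4-dien-1-one | O=C1CC(OC)=C(OC)C(OC)=C1C(O[Si](C)(C)C(C)(C)C)[C@H](OC)[C@@H](O[Si](CC)(CC)CC)c1cc(OCc2ccccc2)c(OC)c(OCc2ccccc2)c1 | intermediate
25 | 2-[(2R,3S)-3-[3,5-bis(benzyloxy)-4-methoxyphenyl]-1-(tert-butyldimethylsilyloxy)-2-methoxy-3-(triethylsilyloxy)propyl]-3,4,5-trimethoxyphenol, both C1 epimers | COc1cc(O)c(c(OC)c1OC)C(O[Si](C)(C)C(C)(C)C)[C@H](OC)[C@@H](O[Si](CC)(CC)CC)c1cc(OCc2ccccc2)c(OC)c(OCc2ccccc2)c1 | intermediate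
26 | 2-[(2R,3S)-3-[3,5-bis(benzyloxy)-4-methoxyphenyl]-1-(tert-butyldimethylsilyloxy)-3-hydroxy-2-methoxypropyl]-3,4,5-trimethoxyphenol, both C1 epimers | COc1cc(O)c(c(OC)c1OC)C(O[Si](C)(C)C(C)(C)C)[C@H](OC)[C@@H](O)c1cc(OCc2ccccc2)c(OC)c(OCc2ccccc2)c1 | intermediate
27 | (2R,3R)-2-[3,5-bis(benzyloxy)-4-methoxyphenyl]-4-(tert-butyldimethylsilyloxy)-3,5,6,7-tetramethoxychromane, both C4 epimers | COc1cc2c(c(OC)c1OC)C(O[Si](C)(C)C(C)(C)C)[C@H](OC)[C@@H](c1cc(OCc3ccccc3)c(OC)c(OCc3ccccc3)c1)O2 | intermediate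
28 | (2R,3S)-2-[3,5-bis(benzyloxy)-4-methoxyphenyl]-3,5,6,7-tetramethoxychroman-4-ol, both C4 epimers | COc1cc2c(c(OC)c1OC)C(O)[C@H](OC)[C@@H](c1cc(OCc3ccccc3)c(OC)c(OCc3ccccc3)c1)O2 | intermediate
29 | (2R,3R)-2-[3,5-bis(benzyloxy)-4-methoxyphenyl]-3,5,6,7-tetramethoxychroman-4-one | COc1cc2c(c(OC)c1OC)C(=O)[C@H](OC)[C@@H](c1cc(OCc3ccccc3)c(OC)c(OCc3ccccc3)c1)O2 | intermediate
30 | (2R,3R)-2-(3,5-dihydroxy-4-methoxyphenyl)-3,5,6,7-tetramethoxychroman-4-one | COc1cc2c(c(OC)c1OC)C(=O)[C@H](OC)[C@@H](c1cc(O)c(OC)c(O)c1)O2 | target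

## Step count and risks

Total step count: 19. Longest linear sequence: 15 steps (5 to 30 through steps 4–6 and 8–19).

Steps most likely to fail:

1. Step 14. The donor-stabilised dialkoxycyclobutenone may open so slowly that vinylketene dimerisation or thermal loss of the ynol ether outruns the cycloaddition, and excess vinylketene may O-acylate the product phenol. Fallback: ring A is bought and joined to the chain by aryllithium addition, setting out from aldehyde 16 and returning at 25. Commercial 3,4,5-trimethoxyphenol is brominated (NBS, MeCN, 0 °C) to 2-bromo-3,4,5-trimethoxyphenol F1 and allylated (allyl bromide, K2CO3, acetone) to 1-(allyloxy)-2-bromo-3,4,5-trimethoxybenzene F2. Bromine–lithium exchange (n-BuLi, THF, −78 °C) gives [2-(allyloxy)-4,5,6-trimethoxyphenyl]lithium F3, which adds to 16 to give the benzylic alcohol (2S,3S)-1-[2-(allyloxy)-4,5,6-trimethoxyphenyl]-3-[3,5-bis(benzyloxy)-4-methoxyphenyl]-2-methoxy-3-(triethylsilyloxy)propan-1-ol F4. Silylation (TBSCl, imidazole, DMF) gives the allyl ether of 25 F5, and deallylation with zerovalent palladium (Pd(PPh3)4, morpholine, THF) gives 25.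

2. Step 3. The delocalised intermediate may be protonated at the methoxy-bearing terminus, giving the transposed 3,4-dimethoxy isomer, or the four-membered ring may be cleaved. Fallback: a radical deoxygenation that sets out from alcohol 2 and returns at 4. Alcohol 2 is converted (phenyl chlorothionoformate, pyridine, DMAP, CH2Cl2, 0 °C) into O-(2,3-dimethoxy-4-oxocyclobut-2-en-1-yl) O-phenyl thiocarbonate F6, which is reduced in a Barton–McCombie chain at room temperature (Bu3SnH, Et3B, air, toluene). Hydrogen-atom transfer to the alkoxyallyl radical is expected at the unhindered hydrogen-bearing terminus, giving 4.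

3. Step 16. The activated, electron-rich benzylic alcohol may ionise, eroding the inversion, or eliminate to an enol ether instead of closing. Fallback: stepwise sulfonate displacement with the phenol masked, setting out from 25 and returning at 27. Phenol 25 is acetylated (Ac2O, pyridine) to the aryl acetate of 25 F7, and the triethylsilyl group is removed (HF·pyridine, pyridine, THF, 0 °C) to the acetate alcohol F8. Mesylation (Ms2O, Et3N, CH2Cl2, −30 °C) gives the benzylic methanesulfonate F9. Treatment with K2CO3 in MeOH–THF at −20 °C cleaves the aryl acetate to the phenol methanesulfonate F10, whose phenoxide closes ring C by SN2 displacement with inversion to give 27.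

## Further compounds

F1 | step 14 | 2-bromo-3,4,5-trimethoxyphenol | COc1cc(O)c(Br)c(OC)c1OC
F2 | step 14 | 1-(allyloxy)-2-bromo-3,4,5-trimethoxybenzene | C=CCOc1cc(OC)c(OC)c(OC)c1Br
F3 | step 14 | [2-(allyloxy)-4,5,6-trimethoxyphenyl]lithium | [Li]c1c(OCC=C)cc(OC)c(OC)c1OC
F4 | step 14 | (2S,3S)-1-[2-(allyloxy)-4,5,6-trimethoxyphenyl]-3-[3,5-bis(benzyloxy)-4-methoxyphenyl]-2-methoxy-3-(triethylsilyloxy)propan-1-ol, both C1 epimers | C=CCOc1cc(OC)c(OC)c(OC)c1C(O)[C@H](OC)[C@@H](O[Si](CC)(CC)CC)c1cc(OCc2ccccc2)c(OC)c(OCc2ccccc2)c1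
F5 | step 14 | allyl ether of 25 | C=CCOc1cc(OC)c(OC)c(OC)c1C(O[Si](C)(C)C(C)(C)C)[C@H](OC)[C@@H](O[Si](CC)(CC)CC)c1cc(OCc2ccccc2)c(OC)c(OCc2ccccc2)c1
F6 | step 3 | O-(2,3-dimethoxy-4-oxocyclobut-2-en-1-yl) O-phenyl thiocarbonate (racemic) | COC1=C(OC)C(=O)C1OC(=S)Oc1ccccc1
F7 | step 16 | aryl acetate of 25 | COc1cc(OC(C)=O)c(c(OC)c1OC)C(O[Si](C)(C)C(C)(C)C)[C@H](OC)[C@@H](O[Si](CC)(CC)CC)c1cc(OCc2ccccc2)c(OC)c(OCc2ccccc2)c1
F8 | step 16 | aryl acetate of 26 | COc1cc(OC(C)=O)c(c(OC)c1OC)C(O[Si](C)(C)C(C)(C)C)[C@H](OC)[C@@H](O)c1cc(OCc2ccccc2)c(OC)c(OCc2ccccc2)c1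
F9 | step 16 | benzylic methanesulfonate of F8 (configuration unchanged) | COc1cc(OC(C)=O)c(c(OC)c1OC)C(O[Si](C)(C)C(C)(C)C)[C@H](OC)[C@@H](OS(C)(=O)=O)c1cc(OCc2ccccc2)c(OC)c(OCc2ccccc2)c1
F10 | step 16 | benzylic methanesulfonate of 26 (configuration unchanged) | COc1cc(O)c(c(OC)c1OC)C(O[Si](C)(C)C(C)(C)C)[C@H](OC)[C@@H](OS(C)(=O)=O)c1cc(OCc2ccccc2)c(OC)c(OCc2ccccc2)c1
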